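The biflavone is disconnected inside ring A of unit 2 (the 7-methoxy-4'-hydroxyflavone half) instead of at the hindered C6–C8'' axis: that benzene ring is grown onto unit 1 (the acacetin half). The feature exploited is the contiguous triad on unit 2, C8a–O, C8–aryl and C7–OMe, with C5–O para to the axis, which is the substitution pattern a cyclobutenone/alkynyl ether benzannulation delivers. In one operation a 5,7-di-O-benzyl-6-(methoxyethynyl) acacetin derivative and 3-benzyloxycyclobutenone form unit 2 C8–C8a and C6–C7, close ring A around the existing aryl–carbon bond and leave one free phenol (future O1) beside an open ortho carbon (C4a) for pyranone construction.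

Key step: step 6

Remark: the target is drawn without an axial descriptor, so the tetra-ortho-substituted 6,8''-axis is taken as stereochemically undefined; compounds 15 onwards are racemic about it. Flavone numbering is used throughout.

Step 1
Reactants: 1 acacetin (5,7-dihydroxy-2-(4-methoxyphenyl)-4H-chromen-4-one)
Product: 2 7-(benzyloxy)-5-hydroxy-2-(4-methoxyphenyl)-4H-chromen-4-one
Conditions: BnBr (1.1 equiv), K2CO3 (1.2 equiv), acetone, reflux
Reagents that add atoms: benzyl bromide, BrCc1ccccc1
Why: Williamson etherification that should stop at O7, because the 7-OH is the acidic, unhindered phenol while the 5-OH is held in a hydrogen bond to the C4 carbonyl.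

Step 2
Reactants: 2 7-(benzyloxy)-5-hydroxy-2-(4-methoxyphenyl)-4H-chromen-4-one
Product: 3 7-(benzyloxy)-5-hydroxy-6-iodo-2-(4-methoxyphenyl)-4H-chromen-4-one
Conditions: BnMe3N ICl2 (1.1 equiv), CaCO3, CH2Cl2/MeOH, rt
Reagents that add atoms: benzyltrimethylammonium dichloroiodate, C[N+](C)(C)Cc1ccccc1.Cl[I-]Cl
Why: electrophilic aromatic iodination, which with this reagent goes ortho to the free chelated 5-OH (C6) when O7 is alkylated, whereas 5,7-dialkoxyflavones react at C8, so iodination is placed before the second benzylation.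

Step 3
Reactants: 3 7-(benzyloxy)-5-hydroxy-6-iodo-2-(4-methoxyphenyl)-4H-chromen-4-one
Product: 4 5,7-bis(benzyloxy)-6-iodo-2-(4-methoxyphenyl)-4H-chromen-4-one
Conditions: BnBr (1.5 equiv), K2CO3 (2 equiv), Bu4NI (cat.), DMF, 60 °C
Reagents that add atoms: benzyl bromide, BrCc1ccccc1
Why: Williamson etherification under more forcing conditions, needed because the 5-OH is hydrogen-bonded and flanked by iodine, and masking it prevents later addition of this phenol to the ynol ether or to a ketene.

Step 4
Reactants: 4 5,7-bis(benzyloxy)-6-iodo-2-(4-methoxyphenyl)-4H-chromen-4-one; 5 chloroacetaldehyde dimethyl acetal (2-chloro-1,1-dimethoxyethane)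
Product: 8 5,7-bis(benzyloxy)-6-(methoxyethynyl)-2-(4-methoxyphenyl)-4H-chromen-4-one, via lithium methoxyacetylide 6 (not isolated), via methoxyethynylzinc chloride 7 (not isolated)
Conditions: 5 (2 equiv), LiNEt2 (6.2 equiv, from n-BuLi and Et2NH), THF, 0 °C; ZnCl2 (2.4 equiv), 0 °C to rt; then 4, Pd(PPh3)4 (5 mol %), THF, 50 °C; aq. NaHCO3 work-up, Et3N-deactivated silica
Reagents that add atoms: none
Why: double elimination and deprotonation of the chloroacetal give the lithium alkoxyacetylide, transmetalation to zinc tempers its basicity so the pyranone is left alone, and the Negishi alkynylation of aryl iodides with alkoxyethynylzinc chlorides is established, the slim sp nucleophile tolerating the two ortho benzyloxy groups.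

Step 5
Reactants: 9 3-ethoxycyclobut-2-en-1-one
Product: 10 3-(benzyloxy)cyclobut-2-en-1-one
Conditions: BnOH (5 equiv), camphorsulfonic acid (5 mol %, anhydrous), toluene, 4 Å sieves, rt, reduced pressure to strip EtOH
Reagents that add atoms: benzyl alcohol, OCc1ccccc1
Why: acid-catalysed alkoxy exchange of a vinylogous ester (addition–elimination at C3 through the same protonated species by which this compound hydrolyses to cyclobutane-1,3-dione), driven by excess benzyl alcohol and removal of ethanol, and chosen so that unit 2 O5 is freed in the final hydrogenolysis.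

Step 6
Reactants: 8 5,7-bis(benzyloxy)-6-(methoxyethynyl)-2-(4-methoxyphenyl)-4H-chromen-4-one; 10 3-(benzyloxy)cyclobut-2-en-1-one
Product: 15 5,7-bis(benzyloxy)-6-[4-(benzyloxy)-2-hydroxy-6-methoxyphenyl]-2-(4-methoxyphenyl)-4H-chromen-4-one, via vinylketene 11 (not isolated), via vinylcyclobutenone adduct 12 (not isolated), via dienylketene 13 (not isolated), via cyclohexadienone tautomer 14 (not isolated)
Conditions: 10 (2.5 equiv, in portions), degassed toluene, 80 °C then 110 °C, sealed vessel; then K2CO3, MeOH, rt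
Reagents that add atoms: none
Why: Proposed new method: heating opens 10 by a 4π-electrocyclic process to vinylketene 11, whose ketene C=C undergoes a polar [2+2] cycloaddition with the ynol ether so that the aryl-bearing alkyne carbon (the nucleophilic end, β to the methoxy oxygen) bonds to the ketene carbonyl carbon (unit 2 C8–C8a) and the methoxy-bearing carbon bonds to the ketene α-carbon (unit 2 C6–C7), giving 12, which opens by a second 4π process to dienylketene 13; ring A then closes by a thermal 6π-electrocyclisation of the ketene carbon onto the terminal methylene to give 14, and enolisation gives phenol 15. The closest known reaction type is the Danheiser benzannulation of cyclobutenones with alkoxyacetylenes; what is untested is the 3-alkoxy group on the cyclobutenone combined with a doubly ortho-substituted aryl group on the ynol ether. No stereocentre survives, since C4 of 12 is lost on ring opening and the new biaryl axis forms as a racemate. The selectivity needed is the orientation of the [2+2] step, which the strong polarisation of the ynol ether by its oxygen and the electrophilic ketene carbon should secure, placing the unit 1 aryl group between OH and OMe with OBn para to it. The methyl ynol ether cannot fragment by retro-ene loss of an alkene, the alkyne is sterically slim between the two benzyloxy groups, and the closing K2CO3/MeOH treatment returns any phenol that was acylated by surplus ketene.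

Step 7
Reactants: 15 5,7-bis(benzyloxy)-6-[4-(benzyloxy)-2-hydroxy-6-methoxyphenyl]-2-(4-methoxyphenyl)-4H-chromen-4-one
Product: 16 3-[5,7-bis(benzyloxy)-2-(4-methoxyphenyl)-4-oxo-4H-chromen-6-yl]-6-(benzyloxy)-2-hydroxy-4-methoxybenzaldehyde
Conditions: MgCl2 (anhydrous, 3 equiv), Et3N (6 equiv), paraformaldehyde (8 equiv), MeCN, reflux; cold 1 M HCl work-up
Reagents that add atoms: paraformaldehyde (formaldehyde source), C=O
Why: magnesium-mediated ortho-formylation (Casnati–Skattebøl), in which the magnesium phenoxide delivers formaldehyde only to the carbon ortho to its oxygen and a second formaldehyde oxidises the benzylic alkoxide by hydride transfer, and the only free ortho carbon is unit 2 C4a because the other carries the biaryl bond.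

Step 8
Reactants: 16 3-[5,7-bis(benzyloxy)-2-(4-methoxyphenyl)-4-oxo-4H-chromen-6-yl]-6-(benzyloxy)-2-hydroxy-4-methoxybenzaldehyde; 17 1-(benzyloxy)-4-ethynylbenzene
Product: 19 5,7-bis(benzyloxy)-6-{4-(benzyloxy)-3-[3-[4-(benzyloxy)phenyl]-1-hydroxyprop-2-yn-1-yl]-2-hydroxy-6-methoxyphenyl}-2-(4-methoxyphenyl)-4H-chromen-4-one, via lithium arylacetylide 18 (not isolated)
Conditions: 17 (3.2 equiv), n-BuLi (3.0 equiv), THF, −78 °C; then 16, −78 to 0 °C; aq. NH4Cl
Reagents that add atoms: none
Why: 1,2-addition of a lithium acetylide to an aldehyde, in which one equivalent deprotonates the phenol and the excess adds to the formyl group, far more electrophilic at low temperature than the γ-pyrone carbonyl of unit 1; the carbinol stereocentre forms without control, as a mixture of diastereomers relative to the axis, and is erased in step 9.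

Step 9
Reactants: 19 propargylic alcohol from step 8
Product: 20 5,7-bis(benzyloxy)-6-{4-(benzyloxy)-3-[3-[4-(benzyloxy)phenyl]prop-2-ynoyl]-2-hydroxy-6-methoxyphenyl}-2-(4-methoxyphenyl)-4H-chromen-4-one
Conditions: MnO2 (activated, 15 equiv), CH2Cl2, rt
Reagents that add atoms: none
Why: MnO2 oxidation of a doubly activated (benzylic and propargylic) alcohol to the ynone, a mild heterogeneous oxidation that should tolerate the free phenol and the benzyl ethers.

Step 10
Reactants: 20 ortho-hydroxyaryl ynone from step 9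
Product: 22 5,7-bis(benzyloxy)-6-{5-(benzyloxy)-2-[4-(benzyloxy)phenyl]-7-methoxy-4-oxo-4H-chromen-8-yl}-2-(4-methoxyphenyl)-4H-chromen-4-one, via diethylamino enone 21 (not isolated)
Conditions: Et2NH (5 equiv), EtOH/THF, rt then 60 °C
Reagents that add atoms: none
Why: amine-mediated 6-endo cyclisation, in which conjugate addition of diethylamine to the ynone gives a β-amino enone that the phenol attacks at the β-carbon with loss of the amine (oxa-Michael addition–elimination), so that only the pyran-4-one and not the 5-exo aurone should form.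

Step 11
Reactants: 22 tetra-O-benzyl biflavone from step 10
Product: 23 5,7-dihydroxy-6-[5-hydroxy-2-(4-hydroxyphenyl)-7-methoxy-4-oxo-4H-chromen-8-yl]-2-(4-methoxyphenyl)-4H-chromen-4-one (target)
Conditions: H2 (1 atm), Pd/C (10 wt % Pd), THF/MeOH, rt
Reagents that add atoms: none
Why: catalytic hydrogenolysis of the four aryl benzyl ethers, which at ambient pressure and temperature should leave the two methyl ethers and the deactivated C2=C3 bonds of both pyranones intact.

Compound list
1 | acacetin, 5,7-dihydroxy-2-(4-methoxyphenyl)-4H-chromen-4-one | COc1ccc(cc1)-c1cc(=O)c2c(O)cc(O)cc2o1 | starting material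
2 | 7-(benzyloxy)-5-hydroxy-2-(4-methoxyphenyl)-4H-chromen-4-one | COc1ccc(cc1)-c1cc(=O)c2c(O)cc(OCc3ccccc3)cc2o1 | intermediate
3 | 7-(benzyloxy)-5-hydroxy-6-iodo-2-(4-methoxyphenyl)-4H-chromen-4-one | COc1ccc(cc1)-c1cc(=O)c2c(O)c(I)c(OCc3ccccc3)cc2o1 | intermediate
4 | 5,7-bis(benzyloxy)-6-iodo-2-(4-methoxyphenyl)-4H-chromen-4-one | COc1ccc(cc1)-c1cc(=O)c2c(OCc3ccccc3)c(I)c(OCc3ccccc3)cc2o1 | intermediate
5 | chloroacetaldehyde dimethyl acetal | COC(CCl)OC | starting material
6 | lithium methoxyacetylide | COC#C[Li] | intermediate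
7 | methoxyethynylzinc chloride | COC#C[Zn]Cl | intermediate
8 | 5,7-bis(benzyloxy)-6-(methoxyethynyl)-2-(4-methoxyphenyl)-4H-chromen-4-one | COC#Cc1c(OCc2ccccc2)cc2oc(-c3ccc(OC)cc3)cc(=O)c2c1OCc1ccccc1 | intermediate
9 | 3-ethoxycyclobut-2-en-1-one | CCOC1=CC(=O)C1 | starting material
10 | 3-(benzyloxy)cyclobut-2-en-1-one | O=C1C=C(OCc2ccccc2)C1 | intermediate
11 | 3-(benzyloxy)buta-1,3-dien-1-one (vinylketene) | C=C(OCc1ccccc1)C=C=O | intermediate
12 | 2-[5,7-bis(benzyloxy)-2-(4-methoxyphenyl)-4-oxo-4H-chromen-6-yl]-4-[1-(benzyloxy)ethenyl]-3-methoxycyclobut-2-en-1-one (racemic) | COC1=C(c2c(OCc3ccccc3)cc3oc(-c4ccc(OC)cc4)cc(=O)c3c2OCc2ccccc2)C(=O)C1C(=C)OCc1ccccc1 | intermediate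
13 | (3E)-2-[5,7-bis(benzyloxy)-2-(4-methoxyphenyl)-4-oxo-4H-chromen-6-yl]-5-(benzyloxy)-3-methoxyhexa-1,3,5-trien-1-one (dienylketene) | O=C=C(c1c(OCc2ccccc2)cc2oc(-c3ccc(OC)cc3)cc(=O)c2c1OCc1ccccc1)/C(OC)=C\C(=C)OCc1ccccc1 | intermediate
14 | 2-[5,7-bis(benzyloxy)-2-(4-methoxyphenyl)-4-oxo-4H-chromen-6-yl]-5-(benzyloxy)-3-methoxycyclohexa-2,4-dien-1-one | COC1=C(c2c(OCc3ccccc3)cc3oc(-c4ccc(OC)cc4)cc(=O)c3c2OCc2ccccc2)C(=O)CC(OCc2ccccc2)=C1 | intermediate
15 | 5,7-bis(benzyloxy)-6-[4-(benzyloxy)-2-hydroxy-6-methoxyphenyl]-2-(4-methoxyphenyl)-4H-chromen-4-one (racemic axis) | COc1ccc(cc1)-c1cc(=O)c2c(OCc3ccccc3)c(-c3c(O)cc(OCc4ccccc4)cc3OC)c(OCc3ccccc3)cc2o1 | intermediate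
16 | 3-[5,7-bis(benzyloxy)-2-(4-methoxyphenyl)-4-oxo-4H-chromen-6-yl]-6-(benzyloxy)-2-hydroxy-4-methoxybenzaldehyde | COc1ccc(cc1)-c1cc(=O)c2c(OCc3ccccc3)c(-c3c(O)c(C=O)c(OCc4ccccc4)cc3OC)c(OCc3ccccc3)cc2o1 | intermediate
17 | 1-(benzyloxy)-4-ethynylbenzene | C#Cc1ccc(OCc2ccccc2)cc1 | starting material
18 | lithium [4-(benzyloxy)phenyl]acetylide | [Li]C#Cc1ccc(OCc2ccccc2)cc1 | intermediate
19 | 5,7-bis(benzyloxy)-6-{4-(benzyloxy)-3-[3-[4-(benzyloxy)phenyl]-1-hydroxyprop-2-yn-1-yl]-2-hydroxy-6-methoxyphenyl}-2-(4-methoxyphenyl)-4H-chromen-4-one (mixture of stereoisomers at the carbinol) | COc1ccc(cc1)-c1cc(=O)c2c(OCc3ccccc3)c(-c3c(O)c(C(O)C#Cc4ccc(OCc5ccccc5)cc4)c(OCc4ccccc4)cc3OC)c(OCc3ccccc3)cc2o1 | intermediate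
20 | 5,7-bis(benzyloxy)-6-{4-(benzyloxy)-3-[3-[4-(benzyloxy)phenyl]prop-2-ynoyl]-2-hydroxy-6-methoxyphenyl}-2-(4-methoxyphenyl)-4H-chromen-4-one | COc1ccc(cc1)-c1cc(=O)c2c(OCc3ccccc3)c(-c3c(O)c(C(=O)C#Cc4ccc(OCc5ccccc5)cc4)c(OCc4ccccc4)cc3OC)c(OCc3ccccc3)cc2o1 | intermediate
21 | 5,7-bis(benzyloxy)-6-{4-(benzyloxy)-3-[3-[4-(benzyloxy)phenyl]-3-(diethylamino)prop-2-enoyl]-2-hydroxy-6-methoxyphenyl}-2-(4-methoxyphenyl)-4H-chromen-4-one (alkene geometry not defined) | COc1ccc(cc1)-c1cc(=O)c2c(OCc3ccccc3)c(-c3c(O)c(C(=O)C=C(N(CC)CC)c4ccc(OCc5ccccc5)cc4)c(OCc4ccccc4)cc3OC)c(OCc3ccccc3)cc2o1 | intermediate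
22 | 5,7-bis(benzyloxy)-6-{5-(benzyloxy)-2-[4-(benzyloxy)phenyl]-7-methoxy-4-oxo-4H-chromen-8-yl}-2-(4-methoxyphenyl)-4H-chromen-4-one | COc1ccc(cc1)-c1cc(=O)c2c(OCc3ccccc3)c(-c3c(OC)cc(OCc4ccccc4)c4c(=O)cc(-c5ccc(OCc6ccccc6)cc5)oc34)c(OCc3ccccc3)cc2o1 | intermediate
23 | 5,7-dihydroxy-6-[5-hydroxy-2-(4-hydroxyphenyl)-7-methoxy-4-oxo-4H-chromen-8-yl]-2-(4-methoxyphenyl)-4H-chromen-4-one (CNP0290866.0) | COc1ccc(-c2cc(=O)c3c(O)c(-c4c(OC)cc(O)c5c(=O)cc(-c6ccc(O)cc6)oc45)c(O)cc3o2)cc1 | target

Total step count: 11. Longest linear sequence: 10 steps (steps 1, 2, 3, 4, 6, 7, 8, 9, 10, 11 from acacetin); step 5 is a one-step side branch.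

Steps most likely to fail

Step 6. The alkoxy-substituted vinylketene may dimerise or polymerise faster than it is captured. The cycloaddition may also be slow at the shielded alkyne or take the reverse orientation, and the ynol ether may degrade on prolonged heating. The fallback makes the axis by a Suzuki–Miyaura biaryl coupling of two complete flavones, a known reaction type for biflavones; it sets out from iodide 4 and returns at 22. Commercial genkwanin (5,4'-dihydroxy-7-methoxyflavone) is bis-benzylated (BnBr, K2CO3, DMF, 70 °C) to 5-(benzyloxy)-2-[4-(benzyloxy)phenyl]-7-methoxy-4H-chromen-4-one F1. Iodination (I2, AgO2CCF3, CH2Cl2, 0 °C), which in 5,7-dialkoxyflavones goes to C8, gives 5-(benzyloxy)-2-[4-(benzyloxy)phenyl]-8-iodo-7-methoxy-4H-chromen-4-one F2. Miyaura borylation (B2pin2, PdCl2(dppf), KOAc, dioxane, 90 °C) gives the 8-pinacolboronate 5-(benzyloxy)-2-[4-(benzyloxy)phenyl]-7-methoxy-8-(4,4,5,5-tetramethyl-1,3,2-dioxaborolan-2-yl)-4H-chromen-4-one F3. Coupling of this boronate with 4 (Pd(OAc)2, SPhos, K3PO4, toluene/water, 100 °C) should give 22, which then needs only step 11.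

Step 5. Acid may cleave the strained four-membered vinylogous ester to acetoacetate-type products instead of exchanging the alkoxy group, or the exchange equilibrium may not be driven to completion. The fallback sets out from 9 and returns at 10. Compound 9 is hydrolysed with cold dilute aqueous HCl to cyclobutane-1,3-dione F4. This acidic enol is then O-benzylated under Mitsunobu conditions (BnOH, PPh3, DIAD, THF, 0 °C), enol ether formation from cyclic 1,3-diones by this reaction being known.

Step 4. Oxidative addition and transmetalation at the doubly ortho-substituted carbon–iodine bond may be slow. Amide- and alkoxide-induced degradation of the flavone, or hydration of the acid-labile ynol ether during isolation, could then win. The fallback sets out from 4 (with 6 as the alkyne source) and returns at 8. Acetylide 6 is quenched with Bu3SnCl and the product distilled to give tributyl(methoxyethynyl)stannane F5. This isolable, base-free reagent is coupled with 4 by a Stille reaction (PdCl2(PPh3)2, Et4NCl, DMF, 60 °C), a known way to make aryl alkoxyacetylenes under neutral conditions.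

Further compounds
F1 | step 6 | 5-(benzyloxy)-2-[4-(benzyloxy)phenyl]-7-methoxy-4H-chromen-4-one | COc1cc(OCc2ccccc2)c2c(=O)cc(-c3ccc(OCc4ccccc4)cc3)oc2c1
F2 | step 6 | 5-(benzyloxy)-2-[4-(benzyloxy)phenyl]-8-iodo-7-methoxy-4H-chromen-4-one | COc1cc(OCc2ccccc2)c2c(=O)cc(-c3ccc(OCc4ccccc4)cc3)oc2c1I
F3 | step 6 | 5-(benzyloxy)-2-[4-(benzyloxy)phenyl]-7-methoxy-8-(4,4,5,5-tetramethyl-1,3,2-dioxaborolan-2-yl)-4H-chromen-4-one | COc1cc(OCc2ccccc2)c2c(=O)cc(-c3ccc(OCc4ccccc4)cc3)oc2c1B1OC(C)(C)C(C)(C)O1
F4 | step 5 | cyclobutane-1,3-dione | O=C1CC(=O)C1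
F5 | step 4 | tributyl(methoxyethynyl)stannane | COC#C[Sn](CCCC)(CCCC)CCCC
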